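The route rests on removing C5, the ester-bearing carbon, from the 3,4-dihydro-2H-pyran (O1, C2 methyl, C3 formyl, C4 side chain, C5 ester, C6): the remainder is a 2,3-dihydrofuran whose enol ether is C4=C6. The key step puts C5 back, with its CO2Me, as a bromo(methoxycarbonyl)carbenoid: cyclopropanation of that enol ether, loss of bromide with opening of the bond shared by both rings, and methanol capture give the six-membered 2-methoxy-2H-pyran-3-carboxylate in one operation. It exploits the β-alkoxyacrylate O1–C6H=C5(CO2Me), in which C5 lies between C6 and C4; the C6 acetal later hands the side chain to C4 by SN2′. The precursor is trans-2-methyl-3-(1,3-dioxolan-2-yl)-2,3-dihydrofuran, made from (S)-5-methylfuran-2(5H)-one.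

Key step: step 4

Remark: the given SMILES is read as the (2S,3R,4R) isomer, i.e. 2,3-trans and 3,4-trans on the ring; (S)-5-methylfuran-2(5H)-one and hydroxytyrosol acetate are taken as purchasable.

Step 1
Reactants: 1 (S)-5-methylfuran-2(5H)-one
Product: 2 (4R,5S)-4-(1,3-dioxolan-2-yl)-5-methyloxolan-2-one
Conditions: 1,3-dioxolane (solvent), Ph2CO (0.2 equiv), hν (350 nm), degassed, rt
Reagents that add atoms: 1,3-dioxolane C1COCO1
Why: Photochemical radical conjugate addition (Giese type): triplet benzophenone abstracts the acetal C–H of dioxolane and the nucleophilic 1,3-dioxolan-2-yl radical should add to the β-carbon of the butenolide on the face anti to the C5 methyl group, which sets the new centre (4R) trans to methyl under neutral conditions that do not racemise the lactone.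

Step 2
Reactants: 2 (4R,5S)-4-(1,3-dioxolan-2-yl)-5-methyloxolan-2-one
Product: 3 (4R,5S)-4-(1,3-dioxolan-2-yl)-5-methyloxolan-2-ol (anomer mixture)
Conditions: DIBAL-H (1.1 equiv), CH2Cl2, −78 °C; Rochelle salt work-up
Reagents that add atoms: none
Why: Partial reduction of a γ-lactone with DIBAL-H at low temperature stops at the aluminium hemiacetal and should give the lactol on work-up, with the dioxolane and both stereocentres untouched.

Step 3
Reactants: 3 (4R,5S)-4-(1,3-dioxolan-2-yl)-5-methyloxolan-2-ol
Product: 5 (2S,3R)-3-(1,3-dioxolan-2-yl)-2-methyl-2,3-dihydrofuran, via lactol mesylate 4 (not isolated)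
Conditions: MsCl (1.2 equiv), Et3N (4 equiv), CH2Cl2, −40 → 40 °C
Reagents that add atoms: none
Why: Dehydration of a lactol through its anomeric mesylate (elimination via the oxocarbenium ion) is the standard entry to 2,3-dihydrofurans, and only the ring CH2 next to the lactol carbon can lose the proton, so the enol ether can form in one position only.

Step 4
Reactants: 5 (2S,3R)-3-(1,3-dioxolan-2-yl)-2-methyl-2,3-dihydrofuran
Product: 8 methyl (5R,6S)-5-(1,3-dioxolan-2-yl)-2-methoxy-6-methyl-5,6-dihydro-2H-pyran-3-carboxylate (anomer mixture), via bromocyclopropane 6 (not isolated), via 2-bromo-2H-pyran 7 (not isolated)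
Conditions: N2CHCO2Me, NBS, DBU, CH2Cl2, 0 °C, cold SiO2 filtration (gives BrC(N2)CO2Me); added to 5, Rh2(esp)2 (1 mol %), CH2Cl2, −40 → 0 °C; then MeOH, 2,6-lutidine, 0 °C → rt
Reagents that add atoms: methyl bromodiazoacetate COC(=O)C(Br)=[N+]=[N-] (made in the flask from methyl diazoacetate COC(=O)C=[N+]=[N-] and N-bromosuccinimide O=C1CCC(=O)N1Br); methanol CO
Why: Proposed new method: the electrophilic dirhodium carbenoid from methyl bromodiazoacetate should add to the electron-rich enol-ether bond C4=C6 of 5 on the face anti to the C3 dioxolanyl group to give bromocyclopropane 6; the O1 lone pair then assists loss of bromide with disrotatory opening of the bond shared by the two rings (cyclopropyl-to-allyl cation), so that the five-membered ring becomes the six-membered oxocarbenium/allyl bromide 7 with C5 and its ester inserted between C6 and C4, and methanol captures it at the oxygen-bearing terminus C6. The closest known reaction types are the dihalocarbene ring expansion of 2,3-dihydrofurans and glycals to 3-halo-2-alkoxy-dihydropyrans and oxepines, and the Ciamician–Dennstedt-type expansion of indoles to quinoline-3-carboxylates with halodiazoacetates under Rh2(esp)2. The only ring closed is the cyclopropane, by [2+1] carbenoid addition; the six-membered ring is not closed but arises from the bicycle by electrocyclic ring opening. The one new stereocentre, the acetal carbon C6, is not controlled (the anomeric effect should favour axial OMe) and is erased in step 6, while C2 and C3 are not touched. The step needs chemoselectivity for cyclopropanation over C–H insertion at the dioxolane and capture at C6 in preference to proton loss, which the high nucleophilicity of the enol ether, the localisation of charge next to O1 and the excess of methanol should secure; a cyclopropane epimer with bromide exo can still ionise stepwise through the donor–acceptor zwitterion.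

Step 5
Reactants: 9 hydroxytyrosol acetate, 2-(3,4-dihydroxyphenyl)ethyl acetate
Product: 10 2-(2,2-dimethyl-1,3-benzodioxol-5-yl)ethyl acetate
Conditions: 2,2-dimethoxypropane, TsOH·H2O (cat.), toluene, reflux, 4 Å MS trap
Reagents that add atoms: 2,2-dimethoxypropane COC(C)(C)OC
Why: Acid-catalysed transketalisation of a catechol with 2,2-dimethoxypropane should give the cyclic acetonide once methanol is removed, and the acetate ester is inert under these conditions.

Step 6
Reactants: 8 methyl (5R,6S)-5-(1,3-dioxolan-2-yl)-2-methoxy-6-methyl-5,6-dihydro-2H-pyran-3-carboxylate; 10 2-(2,2-dimethyl-1,3-benzodioxol-5-yl)ethyl acetate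
Product: 13 methyl (2S,3R,4R)-4-{2-[2-(2,2-dimethyl-1,3-benzodioxol-5-yl)ethoxy]-2-oxoethyl}-3-(1,3-dioxolan-2-yl)-2-methyl-3,4-dihydro-2H-pyran-5-carboxylate, via lithium enolate 11 (not isolated), via Michael adduct enolate 12 (not isolated)
Conditions: 10 (2 equiv), LDA (2 equiv), THF, −78 °C; then 8, −78 → −30 °C; aq. NH4Cl
Reagents that add atoms: none
Why: Michael addition of the lithium ester enolate 11 to the β-carbon C4 of the enoate, anti to the neighbouring C3 dioxolanyl group, should give enolate 12, which expels the C6 methoxide (E1cB; overall an SN2′ addition–elimination as with Morita–Baylis–Hillman-type ethers) to form the β-alkoxyacrylate C5=C6 and set C4 (R) trans to C3.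

Step 7
Reactants: 13 methyl (2S,3R,4R)-4-{2-[2-(2,2-dimethyl-1,3-benzodioxol-5-yl)ethoxy]-2-oxoethyl}-3-(1,3-dioxolan-2-yl)-2-methyl-3,4-dihydro-2H-pyran-5-carboxylate
Product: 14 methyl (2S,3R,4R)-4-{2-[2-(3,4-dihydroxyphenyl)ethoxy]-2-oxoethyl}-3-formyl-2-methyl-3,4-dihydro-2H-pyran-5-carboxylate (target)
Conditions: TFA/H2O/CH2Cl2 (4:1:5), 0 °C → rt
Reagents that add atoms: water O
Why: Acidic ketal hydrolysis should free the C3 aldehyde from the dioxolane and the catechol from its acetonide in one operation, the vinylogous carbonate O1–C6=C5–CO2Me and both esters being stable to it; the epimerisable C3 already sits in the favoured 2,3-trans-3,4-trans arrangement.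

Compound list
1 | (S)-5-methylfuran-2(5H)-one | C[C@@H]1OC(=O)C=C1 | starting material
2 | (4R,5S)-4-(1,3-dioxolan-2-yl)-5-methyloxolan-2-one | O=C1O[C@@H](C)[C@H](C2OCCO2)C1 | intermediate
3 | (4R,5S)-4-(1,3-dioxolan-2-yl)-5-methyloxolan-2-ol (anomer mixture) | OC1O[C@@H](C)[C@H](C2OCCO2)C1 | intermediate
4 | (4R,5S)-4-(1,3-dioxolan-2-yl)-5-methyloxolan-2-yl methanesulfonate (not isolated) | CS(=O)(=O)OC1O[C@@H](C)[C@H](C2OCCO2)C1 | intermediate
5 | (2S,3R)-3-(1,3-dioxolan-2-yl)-2-methyl-2,3-dihydrofuran | C1=CO[C@@H](C)[C@@H]1C2OCCO2 | intermediate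
6 | methyl (3S,4R)-6-bromo-4-(1,3-dioxolan-2-yl)-3-methyl-2-oxabicyclo[3.1.0]hexane-6-carboxylate (not isolated; C1, C5, C6 not defined) | COC(=O)C1(Br)C2O[C@@H](C)[C@H](C3OCCO3)C12 | intermediate
7 | methyl (5R,6S)-2-bromo-5-(1,3-dioxolan-2-yl)-6-methyl-5,6-dihydro-2H-pyran-3-carboxylate (not isolated; in equilibrium with its oxocarbenium bromide) | COC(=O)C1=C[C@@H](C2OCCO2)[C@H](C)OC1Br | intermediate
8 | methyl (5R,6S)-5-(1,3-dioxolan-2-yl)-2-methoxy-6-methyl-5,6-dihydro-2H-pyran-3-carboxylate (anomer mixture) | COC(=O)C1=C[C@@H](C2OCCO2)[C@H](C)OC1OC | intermediate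
9 | hydroxytyrosol acetate, 2-(3,4-dihydroxyphenyl)ethyl acetate | CC(=O)OCCc1ccc(O)c(O)c1 | starting material
10 | 2-(2,2-dimethyl-1,3-benzodioxol-5-yl)ethyl acetate | CC(=O)OCCc1ccc2OC(C)(C)Oc2c1 | intermediate
11 | lithium enolate of 10 (not isolated) | C=C([O-])OCCc1ccc2OC(C)(C)Oc2c1.[Li+] | intermediate
12 | lithium ester enolate of the Michael adduct of 11 to 8 (not isolated) | COC([O-])=C1C(OC)O[C@@H](C)[C@H](C2OCCO2)[C@H]1CC(=O)OCCc1ccc2OC(C)(C)Oc2c1.[Li+] | intermediate
13 | methyl (2S,3R,4R)-4-{2-[2-(2,2-dimethyl-1,3-benzodioxol-5-yl)ethoxy]-2-oxoethyl}-3-(1,3-dioxolan-2-yl)-2-methyl-3,4-dihydro-2H-pyran-5-carboxylate | COC(=O)C1=CO[C@@H](C)[C@H](C2OCCO2)[C@H]1CC(=O)OCCc1ccc2OC(C)(C)Oc2c1 | intermediate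
14 | methyl (2S,3R,4R)-4-{2-[2-(3,4-dihydroxyphenyl)ethoxy]-2-oxoethyl}-3-formyl-2-methyl-3,4-dihydro-2H-pyran-5-carboxylate | COC(=O)C1=CO[C@@H](C)[C@H](C=O)[C@H]1CC(=O)OCCc1ccc(O)c(O)c1 | target

Total step count: 7. Longest linear sequence: 6 steps (steps 1, 2, 3, 4, 6, 7).

Steps most likely to fail

Step 4 (Proposed new method). The carbenoid may be diverted into dimerisation, C–H insertion at the dioxolane acetal C–H or oxonium ylide formation. The cyclopropane may also open as a donor–acceptor pair without ring enlargement, or the cation may lose a proton instead of being captured. The fallback uses known chemistry, sets out from 5 and comes back at 8. Dibromocarbene (CHBr3, KOtBu, pentane, −20 °C) is added to 5 to give (3S,4R)-6,6-dibromo-4-(1,3-dioxolan-2-yl)-3-methyl-2-oxabicyclo[3.1.0]hexane F1. Silver nitrate (AgNO3) and K2CO3 in MeOH open it, in the established ring expansion of dihydrofuran dihalocarbene adducts, to (5R,6S)-3-bromo-5-(1,3-dioxolan-2-yl)-2-methoxy-6-methyl-5,6-dihydro-2H-pyran F2. Methoxycarbonylation of the vinyl bromide (palladium diacetate, dppf, CO 1 atm, MeOH, Et3N, DMF, 70 °C) then gives 8.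

Step 6. The enolate may add 1,2 to an ester carbonyl or act as a base (γ-deprotonation followed by loss of methanol); the face selectivity at C4 may be poor; liberated methoxide may transesterify. The fallback sets out from 10 and 8 and reaches 14 directly. Compound 10 is deacetylated (K2CO3, MeOH) to 2-(2,2-dimethyl-1,3-benzodioxol-5-yl)ethanol F3. This is esterified with 3-tert-butoxy-3-oxopropanoic acid (DCC, DMAP) to tert-butyl 2-(2,2-dimethyl-1,3-benzodioxol-5-yl)ethyl propanedioate F4. Its sodium salt (NaH, THF, 0 °C → rt), a softer and less basic nucleophile, should add to C4 of 8 and expel methoxide to give 1-tert-butyl 3-[2-(2,2-dimethyl-1,3-benzodioxol-5-yl)ethyl] 2-[(2S,3R,4S)-3-(1,3-dioxolan-2-yl)-5-(methoxycarbonyl)-2-methyl-3,4-dihydro-2H-pyran-4-yl]propanedioate F5. TFA/H2O then removes the tert-butyl ester, the acetonide and the dioxolane together, and the malonic half-acid should lose CO2 on warming (dioxane, 80 °C) to give 14.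

Step 3. Chloride may replace the anomeric mesylate without elimination, the acid-sensitive enol ether may oligomerise, and the volatile product may be lost on isolation. The fallback sets out from lactone 2 and comes back at 5, bypassing the lactol. Compound 2 is enolised and O-phosphorylated (KHMDS, (PhO)2P(O)Cl, THF/HMPA, −78 °C) to (4R,5S)-4-(1,3-dioxolan-2-yl)-5-methyl-4,5-dihydrofuran-2-yl diphenyl phosphate F6. Its C–O bond is then reduced with Bu3SnH under Pd(PPh3)4 catalysis (zerovalent palladium) to give 5.

Further compounds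
F1 | step 4 | (3S,4R)-6,6-dibromo-4-(1,3-dioxolan-2-yl)-3-methyl-2-oxabicyclo[3.1.0]hexane | BrC1(Br)C2O[C@@H](C)[C@H](C3OCCO3)C12
F2 | step 4 | (5R,6S)-3-bromo-5-(1,3-dioxolan-2-yl)-2-methoxy-6-methyl-5,6-dihydro-2H-pyran | COC1O[C@@H](C)[C@H](C2OCCO2)C=C1Br
F3 | step 6 | 2-(2,2-dimethyl-1,3-benzodioxol-5-yl)ethanol | OCCc1ccc2OC(C)(C)Oc2c1
F4 | step 6 | tert-butyl 2-(2,2-dimethyl-1,3-benzodioxol-5-yl)ethyl propanedioate | CC(C)(C)OC(=O)CC(=O)OCCc1ccc2OC(C)(C)Oc2c1
F5 | step 6 | 1-tert-butyl 3-[2-(2,2-dimethyl-1,3-benzodioxol-5-yl)ethyl] 2-[(2S,3R,4S)-3-(1,3-dioxolan-2-yl)-5-(methoxycarbonyl)-2-methyl-3,4-dihydro-2H-pyran-4-yl]propanedioate | COC(=O)C1=CO[C@@H](C)[C@H](C2OCCO2)[C@H]1C(C(=O)OC(C)(C)C)C(=O)OCCc1ccc2OC(C)(C)Oc2c1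
F6 | step 3 | (4R,5S)-4-(1,3-dioxolan-2-yl)-5-methyl-4,5-dihydrofuran-2-yl diphenyl phosphate | O=P(Oc1ccccc1)(Oc1ccccc1)OC1=C[C@@H](C2OCCO2)[C@H](C)O1
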